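| flask | substrate | solid reagent | remark | time |
|---|---|---|---|---|
| dusk | 0.10 M | 0.040 M | run made earlier |  |
| spring | 0.10 M | 0.090 M | run made earlier |  |
| noon | 0.15 M | 0.060 M | run made earlier |  |
| flask | 0.10 M | 0.0600 M |  | 25 min |

- dusk (time / min: side product / %, target / %, substrate / %): 2.50: 10, 71, 1; 4.00: 10, 72, 2; 6.00: 13, 75, 0; 8.00: 13, 71, 0; 12.0: 9, 79, 1; 20.0: 12, 81, 0; 30.0: 14, 84, 0
- spring (time / min: side product / %, target / %, substrate / %): 4.00: 10, 75, 0; 8.00: 11, 74, 0; 12.0: 9, 78, 0; 15.0: 12, 77, 0; 20.0: 14, 81, 0; 25.0: 14, 84, 4; 30.0: 9, 81, 0
- noon (time / min: side product / %, target / %, substrate / %): 2.50: 11, 70, 0; 8.00: 11, 76, 2; 15.0: 12, 78, 1; 20.0: 10, 82, 1; 30.0: 14, 84, 2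

(standard deviation of a reading: 1.5 percentage points)

- as a solid, counted per litre of solution: solid reagent
- the numbers in the tables scatter with a standard deviation of 1.5 percentage points
- at the start none of the solid reagent is in solution

- ratio of side product to target at 3.0 s
- ratio of side product to target at 25 min

If target and side product arise side by side, their ratio stands still in time, so I replace the curves by one mean: the late ratio R (a selectivity factor), which is the side product summed over all readings from 20.0 min on, divided by the target summed over the same readings, and it reads 0.151. The flask, with 0.10 M substrate and 0.0600 M solid reagent, lies inside the charges of those runs, so at 25 min I take R.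

In the opposite extreme, target is reached through an unseen intermediate of lifetime τ, so side product grows as t and target as the square of t, and well below τ the ratio is R times 2τ/t. The first dusk reading already gives 0.141 at 2.50 min, so I put τ below that time, and setting it there gives a ceiling of 15.1 at 3.0 s. I place the flask at 3.0 s between R and that ceiling, and with no earlier reading I commit to their geometric mean, 1.51.

The forecast says 0.15 and 0.15, in its words “I extrapolate the same ratio”, so at 3.0 s it stands lower than my figure.

The flask gives 2.59 at 3.0 s, above my midpoint and below the ceiling, and 0.147 at 25 min, where R read 0.151.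

    substrate → side product (k = 0.0120 s⁻¹)
    intermediate → target (k = 0.0370 s⁻¹)
    solid reagent ⇌ partner, rate k3*(cs3 - [partner]) while solid is left; crystals form when [partner] > cs3 (solubility = 8.70 mM, k = 0.0520 s⁻¹)
    substrate ⇌ dormant form (K = 22.0, k = 0.0240 s⁻¹)
    substrate → intermediate (k = 0.0820 s⁻¹)

Side product and target stand level at 6.03 % each after 0.127 min. In the neighbour flask with 0.025 M substrate, R times the final target of 82.2 % gives 12.4 %, and that flask ends with 12.0 % of side product.

The data were generated by integration on assumed constants; scatter was added.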